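## The problem

Melanocin E (15) is flat and achiral, so nothing has to be set in space. The task is to put five substituents on the right carbons of a naphthalene. Ring A (C1, C2, C3, C4, C4a, C8a) carries three contiguous groups beside a free C4–H: the 4-methoxyphenyl group on C1 and formamides on C2 and C3. Ring B (C4a, C5, C6, C7, C8, C8a) is a catechol with OH on C6 and C7. No commercial naphthalene has this 1,2,3,6,7 pattern, and substitution chemistry helps little, because electrophiles prefer alpha positions while both nitrogens sit on beta positions, and C1, C4, C5 and C8 would all be activated at once. The N–C2–C3–N unit is a dissonant 1,2-relationship, so a polar C2–C3 bond formation is not available, and the two nitrogens must arrive together, either in a bought fragment or by addition across a C2=C3 bond. Three groups limit the conditions: neighbouring formamides close to a naphthimidazole under acid and heat, the free catechol is oxidised by air once base is present, and the anisyl methyl ether must outlive the release of the catechol. The feature that opens the problem is the local symmetry of ring B: C6 and C7 bear the same group and C5 and C8 are both CH, so an aryne with its triple bond between C4a and C8a has a mirror plane and takes up an unsymmetrical four-carbon partner in either orientation with the same result. The chain C1–C2–C3–C4 (aryl at one end, H at the other) is the carbon chain of a 2-arylfuran, so in the cycloadduct C2 and C3 form a strained alkene exactly where the two identical nitrogen groups belong, and the furan oxygen bridges C1 and C4 and can later leave as water, which pays for the aromatisation without loss of nitrogen.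

## Retrosynthesis

**15 ⇒ 14.**
- Cut: the two catechol O–H bonds are exchanged for O–CH2Ph bonds.
- Why here: only a benzyl-type ether leaves under neutral conditions (hydrogenolysis) that touch neither the anisyl methyl ether nor the formamides. Methyl ethers could not be told apart from the anisyl OMe, and acetal-type masks would need acid on the finished bis(formamide).
- Gain: 14 has the same skeleton but is stable to air.
- Demand on the forward step: it only has to cleave two benzylic C–O bonds.

**14 ⇒ 12 (through 13).**
- Cut: ring A is de-aromatised by adding water back, with oxygen bonded to C1 and C4 as a bridge and hydrogen returned to C2 and C3.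
- Why here: aromatisation by loss of water needs no oxidant and expels oxygen rather than nitrogen. The neighbouring options (dehydrogenation of a dihydronaphthalene, or reductive removal of a bridge oxygen) need redox reagents next to electron-rich rings.
- Gain: ionisation is easy on both sides. A cation at C1 is stabilised by the anisyl ring and by the C6 oxygen para to C8a, and a cation at C4 by the C7 oxygen para to C4a.
- Demand on the forward step: catalytic acid mild enough to spare the product.

**12 ⇒ 11 ⇒ 9 ⇒ 8.**
- Cut: the two N–CHO bonds, then C2–N and C3–N together, which leaves the C2=C3 alkene of 8.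
- Why here: because N–C2–C3–N is dissonant, adding two nitrogen atoms across an existing C2=C3 bond is better than joining C2 to C3. This alkene is the only one in 8, is strained, and is open on its exo face. Carrying the nitrogens on the furan instead would need a multi-step heterocycle with N–H groups that arynes attack, and would then require a reductive loss of oxygen.
- Gain: 8 contains only C, H and O.
- Demand on the forward steps: a vicinal diazidation near neutrality, a mild reduction and a neutral formylation.

**8 ⇒ 7 + 3.**
- Cut: C1–C8a and C4–C4a in a retro-[4+2] step.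
- Why here: this is the only pair of ring A bonds whose cleavage gives one symmetric partner (7) and one partner in which the aryl group is already on the right terminal carbon (3), so no regiochemical question arises. A cut at C1–C2 and C3–C4 would call for an electron-rich cis-enediamine dienophile that has no easily removed form, and a single cut at C1–C8a leaves two aryl rings competing for closure.
- Gain: the product has three rings more than either component needs to be made with.
- Demand on the forward reaction: the aryne must be trapped faster than it is consumed by organolithium species.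

**7 ⇒ 6 ⇒ 5 ⇒ 4, and 3 ⇒ 1 + 2.**
- The aryne comes from the ortho-dibromide 5 by exchange and loss of LiBr, and 5 comes from commercial 4 by cutting two O–benzyl bonds.
- The furan 3 is cut at its aryl–furyl bond into two commercial partners.
- Both run-ups are one step long.

## Roads not taken

**Alternative 1:** the most obvious cut is the biaryl bond at C1.
- Forward key step: Suzuki–Miyaura coupling of an anisylboron partner with 6,7-bis(benzyloxy)-1-bromonaphthalene-2,3-diamine A2, made by monobromination of 6,7-bis(benzyloxy)naphthalene-2,3-diamine A1.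
- The 2,3,6,7-tetraheteroatom core A1 is not available and would be built on a bought naphthalene by placing each heteroatom in a separate operation.
- A1 offers two equivalent alpha positions beside the amines (C1, C4) and two more beside the ethers (C5, C8), so halogenation must stop after one of four activated sites.
- The coupling then occurs at a position flanked by an ortho amine and the peri C8–H, next to a chelating ortho-diamine.
- The key step makes one bond and leaves ring construction and both nitrogens unsolved. The chosen plan buys the biaryl bond in a simple furan and makes ring A with it.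

**Alternative 2:** the biomimetic cut is C1–C8a.
- Forward key step: six-electron electrocyclisation and oxidation of N,N'-{(1Z,3Z)-1-[3,4-bis(benzyloxy)phenyl]-4-(4-methoxyphenyl)buta-1,3-diene-2,3-diyl}diformamide A3.
- It brings the formamides in directly, but both ends of A3 carry an aryl ring. Closure of the anisyl ring onto C4 is equally allowed and leads to N,N'-{1-[3,4-bis(benzyloxy)phenyl]-7-methoxynaphthalene-2,3-diyl}diformamide A4, and the catechol ring itself has two ortho positions.
- The central double bond of the reacting triene must hold ring B cis to C2. That is the opposite of the Z geometry drawn in A3, so irradiation has to isomerise before it closes.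
- An external oxidant is needed beside electron-rich enamides.
- A3 still contains the dissonant C2–C3 bond, which would have to be made by cross-coupling two different alpha-formamidovinyl units. The chosen plan has no choice of ring, site or alkene geometry to control.

**Alternative 3:** the same C1–C8a bond can be cut in the polar sense.
- Forward key step: Bradsher-type cyclodehydration of 4-[3,4-bis(benzyloxy)benzyl]-5-(4-methoxybenzoyl)-1,3-dihydro-2H-imidazol-2-one A5, in which the ring holds C2=C3 cis and C8a (para to the C6 oxygen) attacks the ketone. Only the right ring can close, which is attractive.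
- The ketone of A5 is both an anisoyl group and a vinylogous urea, and therefore a poor electrophile. The strong hot acid it needs would strip benzyl ethers.
- The product, 6,7-bis(benzyloxy)-4-(4-methoxyphenyl)-1,3-dihydro-2H-naphtho[2,3-d]imidazol-2-one A6, holds the nitrogens in an aromatic cyclic urea that opens only under forcing hydrolysis.
- A5 itself takes several steps. The chosen plan carries nitrogen as azide, released under neutral conditions.

Key step: step 3

Assumption: the naphthalene numbering of the target is used for all bicyclic intermediates. Compounds 8 to 13 are racemates drawn as one enantiomer. The exo,exo arrangement at C2/C3 in 9 to 12 is the expected one, and any other C2/C3 diastereomer would be carried along, since all four sp3 centres are erased in step 7.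

## Steps

Step 1
Reactants: 1 4-bromoanisole; 2 furan-2-boronic acid
Product: 3 2-(4-methoxyphenyl)furan
Conditions: Pd(PPh3)4 (3 mol%), Na2CO3 (2 equiv), DME/H2O, 80 °C
Reagents that add atoms: none
Why: Suzuki–Miyaura coupling in which zerovalent palladium inserts into the C–Br bond of 1 and the 2-furyl group is transferred from boron; a small excess of 2 offsets protodeboronation.

Step 2
Reactants: 4 4,5-dibromobenzene-1,2-diol
Product: 5 1,2-bis(benzyloxy)-4,5-dibromobenzene
Conditions: BnBr (2.3 equiv), K2CO3 (3 equiv), DMF, 60 °C, under N2
Reagents that add atoms: benzyl bromide, BrCc1ccccc1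
Why: Double Williamson etherification of an acidic catechol; benzyl is chosen because it falls at the end under neutral hydrogenolysis that spares the anisyl methyl ether and the formamides.

Step 3
Reactants: 5 1,2-bis(benzyloxy)-4,5-dibromobenzene; 3 2-(4-methoxyphenyl)furan
Product: 8 rac-6,7-bis(benzyloxy)-1-(4-methoxyphenyl)-1,4-dihydro-1,4-epoxynaphthalene, via [4,5-bis(benzyloxy)-2-bromophenyl]lithium 6 (not isolated), via 4,5-bis(benzyloxy)benzyne 7 (not isolated)
Conditions: 3 (1.5 equiv), n-BuLi (1.05 equiv, slow addition), THF, −78 °C → rt; aq. NaHCO3 work-up, Et3N-deactivated silica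
Reagents that add atoms: none
Why: Bromine–lithium exchange on 5 gives 6, which loses LiBr on warming to the aryne 7, and 7 is trapped by the furan diene of 3 in a concerted suprafacial [4+2] cycloaddition, the closest known type being the aryne–furan Diels–Alder reaction of 4,5-dialkoxy-1,2-dibromobenzenes. The step closes ring A in an intermolecular six-membered cycloaddition mode, forming C1–C8a and C4–C4a at once and leaving the furan oxygen as a C1–O–C4 bridge. The new stereocentres C1 and C4 are tied to each other by the bridge (only the cis-bridged arrangement can exist), 8 is racemic, and both centres are erased in step 7. The one selectivity an unsymmetrical furan would normally demand is orientation, and none is needed here because 7 has a mirror plane through the midpoints of C4a–C8a and C6–C7, so both orientations give the same 8 with the anisyl group on C1. Chemoselectivity between the diene and the organolithium species is secured by adding n-BuLi slowly to a mixture that already holds an excess of 3, so that 7 never meets much n-BuLi or 6. Exchange at bromine at −78 °C is far faster than metalation of the free alpha C–H of the furan or of the benzylic OCH2 groups. The product is kept away from acid because its C1–O bond ionises easily.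

Step 4
Reactants: 8 rac-6,7-bis(benzyloxy)-1-(4-methoxyphenyl)-1,4-dihydro-1,4-epoxynaphthalene
Product: 9 rac-(2-exo,3-exo)-2,3-diazido-6,7-bis(benzyloxy)-1-(4-methoxyphenyl)-1,2,3,4-tetrahydro-1,4-epoxynaphthalene
Conditions: Fe(OAc)2 (10 mol%), 2,6-bis(4,5-dihydrooxazol-2-yl)pyridine (12 mol%), 1-hydroxy-1,2-benziodoxol-3(1H)-one (1.3 equiv), TMSN3 (4 equiv), 2,6-di-tert-butylpyridine (0.2 equiv), CH2Cl2/MeCN, rt
Reagents that add atoms: azidotrimethylsilane, C[Si](C)(C)N=[N+]=[N-]
Why: Iron-catalysed radical diazidation of an alkene, in which an azido radical adds to the strained C2=C3 bond at the less hindered C3 and the C2 radical takes a second azide from an iron azide species. Both C–N bonds are expected on the exo face (syn to the oxygen bridge) because ring B screens the endo face, and the outcome at C2/C3 does not matter later. The acetate salt and the hindered base keep strong silicon or iron Lewis acids away from the labile C1–O bond.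

Step 5
Reactants: 9 rac-(2-exo,3-exo)-2,3-diazido-6,7-bis(benzyloxy)-1-(4-methoxyphenyl)-1,2,3,4-tetrahydro-1,4-epoxynaphthalene
Product: 11 rac-(2-exo,3-exo)-6,7-bis(benzyloxy)-1-(4-methoxyphenyl)-1,2,3,4-tetrahydro-1,4-epoxynaphthalene-2,3-diamine, via bis(trimethyliminophosphorane) 10 (not isolated)
Conditions: PMe3 (3 equiv), THF, 0 °C → rt; then H2O, 40 °C
Reagents that add atoms: none
Why: Staudinger reduction, in which each azide loses N2 to give the iminophosphorane that water hydrolyses; the small phosphine reaches the hindered C2 azide. The neutral to basic medium spares the benzyl ethers and the oxygen bridge, and no stereocentre is touched.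

Step 6
Reactants: 11 rac-(2-exo,3-exo)-6,7-bis(benzyloxy)-1-(4-methoxyphenyl)-1,2,3,4-tetrahydro-1,4-epoxynaphthalene-2,3-diamine
Product: 12 rac-N,N'-[(2-exo,3-exo)-6,7-bis(benzyloxy)-1-(4-methoxyphenyl)-1,2,3,4-tetrahydro-1,4-epoxynaphthalene-2,3-diyl]diformamide
Conditions: HCO2Et (solvent), 60 °C, sealed tube
Reagents that add atoms: ethyl formate, CCOC=O
Why: Aminolysis of a formate ester by two primary aliphatic amines under acid-free conditions, so the bridge survives. At this sp3 stage the two formamides cannot close to an aromatic imidazole.

Step 7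
Reactants: 12 rac-N,N'-[(2-exo,3-exo)-6,7-bis(benzyloxy)-1-(4-methoxyphenyl)-1,2,3,4-tetrahydro-1,4-epoxynaphthalene-2,3-diyl]diformamide
Product: 14 N,N'-[6,7-bis(benzyloxy)-1-(4-methoxyphenyl)naphthalene-2,3-diyl]diformamide, via ring-opened 3,4-cis hydroxy enamide 13 (not isolated)
Conditions: p-TsOH·H2O (10 mol%), 4 Å molecular sieves, CH2Cl2, 0 °C → rt
Reagents that add atoms: none
Why: Acid-catalysed dehydrative aromatisation of a 1,4-epoxytetralin, in which C1–O ionises to a cation held by the anisyl ring and the C6 oxygen and loss of H from C2 gives 13. The C4–OH then ionises with help from the C7 oxygen, and loss of H from C3 completes ring A. Oxygen is the leaving group, so both nitrogens stay, and all four stereocentres vanish.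

Step 8
Reactants: 14 N,N'-[6,7-bis(benzyloxy)-1-(4-methoxyphenyl)naphthalene-2,3-diyl]diformamide
Product: 15 melanocin E, N,N'-[6,7-dihydroxy-1-(4-methoxyphenyl)naphthalene-2,3-diyl]diformamide
Conditions: H2 (1 atm), Pd/C (10 wt%), THF/MeOH, rt; filtration and concentration under argon
Reagents that add atoms: none
Why: Hydrogenolysis of two aryl benzyl ethers under neutral conditions; formamides, the aryl methyl ether and the naphthalene are inert at one atmosphere. The catechol is released only in the last operation and in the absence of base and air.

## Compound list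

1 | 4-bromoanisole | COc1ccc(Br)cc1 | starting material
2 | furan-2-boronic acid | OB(O)c1ccco1 | starting material
3 | 2-(4-methoxyphenyl)furan | COc1ccc(cc1)-c1ccco1 | intermediate
4 | 4,5-dibromobenzene-1,2-diol | Oc1cc(Br)c(Br)cc1O | starting material
5 | 1,2-bis(benzyloxy)-4,5-dibromobenzene | Brc1cc(OCc2ccccc2)c(OCc2ccccc2)cc1Br | intermediate
6 | [4,5-bis(benzyloxy)-2-bromophenyl]lithium | [Li]c1cc(OCc2ccccc2)c(OCc2ccccc2)cc1Br | intermediate
7 | 4,5-bis(benzyloxy)benzyne | C1#CC=C(OCc2ccccc2)C(OCc2ccccc2)=C1 | intermediate
8 | rac-6,7-bis(benzyloxy)-1-(4-methoxyphenyl)-1,4-dihydro-1,4-epoxynaphthalene | COc1ccc(cc1)[C@]12O[C@H](C=C1)c1cc(OCc3ccccc3)c(OCc3ccccc3)cc12 | intermediate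
9 | rac-(2-exo,3-exo)-2,3-diazido-6,7-bis(benzyloxy)-1-(4-methoxyphenyl)-1,2,3,4-tetrahydro-1,4-epoxynaphthalene | COc1ccc(cc1)[C@]12O[C@H]([C@H](N=[N+]=[N-])[C@@H]1N=[N+]=[N-])c1cc(OCc3ccccc3)c(OCc3ccccc3)cc12 | intermediate
10 | rac-(2-exo,3-exo)-2,3-bis[(trimethyl-λ5-phosphanylidene)amino] analogue of 9 | COc1ccc(cc1)[C@]12O[C@H]([C@H](N=P(C)(C)C)[C@@H]1N=P(C)(C)C)c1cc(OCc3ccccc3)c(OCc3ccccc3)cc12 | intermediate
11 | rac-(2-exo,3-exo)-6,7-bis(benzyloxy)-1-(4-methoxyphenyl)-1,2,3,4-tetrahydro-1,4-epoxynaphthalene-2,3-diamine | COc1ccc(cc1)[C@]12O[C@H]([C@H](N)[C@@H]1N)c1cc(OCc3ccccc3)c(OCc3ccccc3)cc12 | intermediate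
12 | rac-N,N'-[(2-exo,3-exo)-6,7-bis(benzyloxy)-1-(4-methoxyphenyl)-1,2,3,4-tetrahydro-1,4-epoxynaphthalene-2,3-diyl]diformamide | COc1ccc(cc1)[C@]12O[C@H]([C@H](NC=O)[C@@H]1NC=O)c1cc(OCc3ccccc3)c(OCc3ccccc3)cc12 | intermediate
13 | rac-N,N'-[(3,4-cis)-6,7-bis(benzyloxy)-4-hydroxy-1-(4-methoxyphenyl)-3,4-dihydronaphthalene-2,3-diyl]diformamide | COc1ccc(cc1)C1=C(NC=O)[C@@H](NC=O)[C@@H](O)c2cc(OCc3ccccc3)c(OCc3ccccc3)cc12 | intermediate
14 | N,N'-[6,7-bis(benzyloxy)-1-(4-methoxyphenyl)naphthalene-2,3-diyl]diformamide | COc1ccc(-c2c(NC=O)c(NC=O)cc3cc(OCc4ccccc4)c(OCc4ccccc4)cc23)cc1 | intermediate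
15 | melanocin E | COc1ccc(-c2c(NC=O)c(NC=O)cc3cc(O)c(O)cc23)cc1 | target

## Step count and least certain steps

Total step count: 8. Longest linear sequence: 7 (steps 2 to 8, from 4).

**Step 3 (key step).**
- Most likely failure: the aryne is intercepted by n-BuLi or by the aryllithium before it meets the diene. The aryl group on the furan adds bulk at one terminus and takes the diene into conjugation, which slows trapping relative to the parent furan.
- Second failure mode: acid-catalysed isomerisation of the adduct during isolation, because its C1–O bond ionises readily.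
- Fallback: give up the aryne and reach 8 through an isobenzofuran, setting out from 5. Bromine–magnesium exchange with i-PrMgCl·LiCl at −20 °C (the arylmagnesium species keeps its neighbouring bromide at this temperature) and addition to 4-methoxybenzaldehyde give the carbinol [4,5-bis(benzyloxy)-2-bromophenyl](4-methoxyphenyl)methanol F1. Treatment with n-BuLi (2.2 equiv) and then DMF converts it into the lactol 5,6-bis(benzyloxy)-3-(4-methoxyphenyl)-1,3-dihydro-2-benzofuran-1-ol F2. A trace of acetic acid in warm toluene dehydrates F2 to 5,6-bis(benzyloxy)-1-(4-methoxyphenyl)-2-benzofuran F3. This is trapped as it forms by (E)-1,2-bis(phenylsulfonyl)ethene in a Diels–Alder reaction to give rac-6,7-bis(benzyloxy)-1-(4-methoxyphenyl)-2,3-trans-bis(phenylsulfonyl)-1,2,3,4-tetrahydro-1,4-epoxynaphthalene F4, whose sulfonyl groups also protect the bridge against ionisation. Reductive elimination of both sulfonyl groups with Na(Hg) in Na2HPO4-buffered MeOH/THF gives the alkene, and the route is rejoined at 8.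

**Step 4.**
- Most likely failure: ionisation of the C1–O bond by adventitious silicon or iron Lewis acids, followed by capture of the allylic benzhydryl-type cation by azide or by loss of the C4 proton.
- Further risks: a 1,2-shift of the anisyl group from C1 to the C2 radical before azide transfer, and hydrogen abstraction from the benzylic OCH2 groups.
- Fallback: put oxygen on C2/C3 first and exchange it for nitrogen on the aromatic ring, setting out from 8.
  - OsO4 (cat.) with N-methylmorpholine N-oxide in acetone/H2O gives the exo-cis diol rac-(2-exo,3-exo)-6,7-bis(benzyloxy)-1-(4-methoxyphenyl)-1,2,3,4-tetrahydro-1,4-epoxynaphthalene-2,3-diol F5.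
  - Catalytic p-TsOH dehydrates F5 to 6,7-bis(benzyloxy)-1-(4-methoxyphenyl)naphthalene-2,3-diol F6.
  - Tf2O/pyridine gives the bis(triflate) 6,7-bis(benzyloxy)-1-(4-methoxyphenyl)naphthalene-2,3-diyl bis(trifluoromethanesulfonate) F7.
  - Double Buchwald–Hartwig amination with benzophenone imine (Pd2(dba)3, rac-BINAP, Cs2CO3, toluene, 100 °C) gives the bis(imine) 6,7-bis(benzyloxy)-N2,N3-bis(diphenylmethylidene)-1-(4-methoxyphenyl)naphthalene-2,3-diamine F8.
  - Aqueous citric acid in THF releases 6,7-bis(benzyloxy)-1-(4-methoxyphenyl)naphthalene-2,3-diamine F9.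
  - Acetic formic anhydride in THF at −20 °C formylates both amines faster than the monoformamide can cyclise, and the route is rejoined at 14.

**Step 7.**
- Most likely failure: condensation of the two neighbouring formamides of the aromatic product to a naphthimidazole under the acid that drives the dehydration.
- Further risks: stalling after participation of the C2 formamide oxygen at the C1 cation (oxazoline formation), and hydrolysis of a formamide by the water released.
- Fallback: change the order so that no formamide ever sees acid, setting out from 11. Boc2O in THF gives the bis(carbamate) rac-di-tert-butyl [(2-exo,3-exo)-6,7-bis(benzyloxy)-1-(4-methoxyphenyl)-1,2,3,4-tetrahydro-1,4-epoxynaphthalene-2,3-diyl]dicarbamate F10. Trifluoroacetic acid in CH2Cl2 opens the bridge, dehydrates and removes both carbamates to give, after neutralisation, 6,7-bis(benzyloxy)-1-(4-methoxyphenyl)naphthalene-2,3-diamine F9. Formylation with acetic formic anhydride at −20 °C rejoins the route at 14.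

## Further compounds

F1 | step 3 | rac-[4,5-bis(benzyloxy)-2-bromophenyl](4-methoxyphenyl)methanol | COc1ccc(cc1)[C@H](O)c1cc(OCc2ccccc2)c(OCc2ccccc2)cc1Br
F2 | step 3 | 5,6-bis(benzyloxy)-3-(4-methoxyphenyl)-1,3-dihydro-2-benzofuran-1-ol (racemic, anomeric mixture, one isomer drawn) | COc1ccc(cc1)[C@H]1O[C@@H](O)c2cc(OCc3ccccc3)c(OCc3ccccc3)cc12
F3 | step 3 | 5,6-bis(benzyloxy)-1-(4-methoxyphenyl)-2-benzofuran | COc1ccc(cc1)C1=C2C=C(OCc3ccccc3)C(OCc3ccccc3)=CC2=CO1
F4 | step 3 | rac-6,7-bis(benzyloxy)-1-(4-methoxyphenyl)-2,3-trans-bis(phenylsulfonyl)-1,2,3,4-tetrahydro-1,4-epoxynaphthalene | COc1ccc(cc1)[C@]12O[C@H]([C@H](S(=O)(=O)c3ccccc3)[C@H]1S(=O)(=O)c3ccccc3)c1cc(OCc3ccccc3)c(OCc3ccccc3)cc12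
F5 | step 4 | rac-(2-exo,3-exo)-6,7-bis(benzyloxy)-1-(4-methoxyphenyl)-1,2,3,4-tetrahydro-1,4-epoxynaphthalene-2,3-diol | COc1ccc(cc1)[C@]12O[C@H]([C@H](O)[C@@H]1O)c1cc(OCc3ccccc3)c(OCc3ccccc3)cc12
F6 | step 4 | 6,7-bis(benzyloxy)-1-(4-methoxyphenyl)naphthalene-2,3-diol | COc1ccc(cc1)-c1c(O)c(O)cc2cc(OCc3ccccc3)c(OCc3ccccc3)cc12
F7 | step 4 | 6,7-bis(benzyloxy)-1-(4-methoxyphenyl)naphthalene-2,3-diyl bis(trifluoromethanesulfonate) | COc1ccc(cc1)-c1c(OS(=O)(=O)C(F)(F)F)c(OS(=O)(=O)C(F)(F)F)cc2cc(OCc3ccccc3)c(OCc3ccccc3)cc12
F8 | step 4 | 6,7-bis(benzyloxy)-N2,N3-bis(diphenylmethylidene)-1-(4-methoxyphenyl)naphthalene-2,3-diamine | COc1ccc(cc1)-c1c(N=C(c3ccccc3)c3ccccc3)c(N=C(c3ccccc3)c3ccccc3)cc2cc(OCc3ccccc3)c(OCc3ccccc3)cc12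
F9 | step 4 | 6,7-bis(benzyloxy)-1-(4-methoxyphenyl)naphthalene-2,3-diamine | COc1ccc(cc1)-c1c(N)c(N)cc2cc(OCc3ccccc3)c(OCc3ccccc3)cc12
F10 | step 7 | rac-di-tert-butyl [(2-exo,3-exo)-6,7-bis(benzyloxy)-1-(4-methoxyphenyl)-1,2,3,4-tetrahydro-1,4-epoxynaphthalene-2,3-diyl]dicarbamate | COc1ccc(cc1)[C@]12O[C@H]([C@H](NC(=O)OC(C)(C)C)[C@@H]1NC(=O)OC(C)(C)C)c1cc(OCc3ccccc3)c(OCc3ccccc3)cc12
A1 | alternative 1 | 6,7-bis(benzyloxy)naphthalene-2,3-diamine | Nc1cc2cc(OCc3ccccc3)c(OCc3ccccc3)cc2cc1N
A2 | alternative 1 | 6,7-bis(benzyloxy)-1-bromonaphthalene-2,3-diamine | Nc1cc2cc(OCc3ccccc3)c(OCc3ccccc3)cc2c(Br)c1N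
A3 | alternative 2 | N,N'-{(1Z,3Z)-1-[3,4-bis(benzyloxy)phenyl]-4-(4-methoxyphenyl)buta-1,3-diene-2,3-diyl}diformamide | COc1ccc(cc1)/C=C(\NC=O)/C(/NC=O)=C/c1ccc(OCc2ccccc2)c(OCc2ccccc2)c1
A4 | alternative 2 | N,N'-{1-[3,4-bis(benzyloxy)phenyl]-7-methoxynaphthalene-2,3-diyl}diformamide | COc1ccc2cc(NC=O)c(NC=O)c(-c3ccc(OCc4ccccc4)c(OCc4ccccc4)c3)c2c1
A5 | alternative 3 | 4-[3,4-bis(benzyloxy)benzyl]-5-(4-methoxybenzoyl)-1,3-dihydro-2H-imidazol-2-one | COc1ccc(cc1)C(=O)C1=C(Cc2ccc(OCc3ccccc3)c(OCc3ccccc3)c2)NC(=O)N1
A6 | alternative 3 | 6,7-bis(benzyloxy)-4-(4-methoxyphenyl)-1,3-dihydro-2H-naphtho[2,3-d]imidazol-2-one | COc1ccc(cc1)-c1c2NC(=O)Nc2cc2cc(OCc3ccccc3)c(OCc3ccccc3)cc12
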